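**Plan**

1. Chain labels used below: C1 = lactone carbonyl, C2 (Me), C3 (ketone), C4 (tertiary carbinol), C5 to C12, C13 = ethyl-bearing carbinol carbon. Systematic names use ring locants (chain Cn = ring atom n+1).
2. Retrosynthesis: the C3 ketone goes back to a C3 carbinol, then the ring bond C5–C6 is cut. The homoallylic tertiary carbinol C4(OH)–C5H2–C6(Me)=C7H inside the 14-membered lactone is the retron of a reductive alkyne–epoxide coupling (C4/C5 as a 2,2-disubstituted epoxide, C6≡C7 as a methyl alkyne). Further cuts: the epoxide (to C4=C5), the C13–O ester bond, the C2–C3 aldol bond and the C10–C11 diene bond.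
3. Forward: a C6–C13 alkynyl dienol (Evans alkylation, alkyne homologation, Negishi coupling with a (Z)-β-iodo Baylis–Hillman-type ester) and a C1–C5 acid (Evans aldol with a 2-substituted acrolein) are esterified. Hydroxyl-directed epoxidation then arms C4/C5, the nickel-catalysed reductive macrocyclisation closes the only ring, and C3 oxidation and desilylation finish.
4. Stereochemistry: C8 from auxiliary-controlled alkylation; C13 from a catalytic enantioselective three-component iodo-aldol coupling, which also fixes C11=C12; C2 and the temporary C3 carbinol from the Evans syn-aldol; C4 from the C3-hydroxyl-directed epoxidation; C6=C7 (E) from syn addition of C5 and H across the alkyne in the ring closure.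
5. Helper: the C3 carbinol controls C2, directs the C4 epoxidation and keeps the epoxide from being an α,β-epoxy ketone during nickel catalysis; it is oxidised to the ketone after ring closure.

Key step: step 18

Assumption: in step 6 the oxazaborolidinium catalyst is used as whichever enantiomer gives the (S)-carbinol; the sense of induction is to be established on the first run.

**Route**

Step 1
Reactants: 1 (4R)-4-benzyl-3-propanoyl-1,3-oxazolidin-2-one; 2 2,3-dibromoprop-1-ene
Product: 4 (4R)-4-benzyl-3-[(2S)-4-bromo-2-methylpent-4-enoyl]-1,3-oxazolidin-2-one, via sodium enolate 3 (not isolated)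
Conditions: NaN(SiMe3)2, THF, −78 °C; then 2, −78 to −45 °C
Reagents that add atoms: none
Why: Evans asymmetric alkylation, in which the chelated (Z)-sodium enolate is alkylated by the allylic bromide on the face opposite the benzyl group, which sets C8 as (S) while the vinylic bromide stays inert.

Step 2
Reactants: 4 (4R)-4-benzyl-3-[(2S)-4-bromo-2-methylpent-4-enoyl]-1,3-oxazolidin-2-one
Product: 5 (2S)-4-bromo-2-methylpent-4-en-1-ol
Conditions: LiBH4, MeOH (1 equiv), Et2O, 0 °C
Reagents that add atoms: none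
Why: Reductive cleavage of the N-acyl oxazolidinone by LiBH4 should give the primary alcohol without touching the stereocentre or the alkenyl bromide, and the auxiliary is recovered.

Step 3
Reactants: 5 (2S)-4-bromo-2-methylpent-4-en-1-ol
Product: 6 (2S)-4-bromo-2-methylpent-4-enal
Conditions: Dess–Martin periodinane, pyridine, CH2Cl2, 0 °C to rt
Reagents that add atoms: none
Why: Dess–Martin oxidation under buffered, non-epimerising conditions should give the α-branched aldehyde, which is used crude.

Step 4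
Reactants: 6 (2S)-4-bromo-2-methylpent-4-enal
Product: 7 (4S)-2-bromo-4-methylhex-1-en-5-yne
Conditions: dimethyl (1-diazo-2-oxopropyl)phosphonate, K2CO3, MeOH, 0 °C to rt
Reagents that add atoms: dimethyl (1-diazo-2-oxopropyl)phosphonate, COP(=O)(OC)C(=[N+]=[N-])C(C)=O
Why: Seyferth–Gilbert homologation with the Ohira–Bestmann reagent under mild K2CO3/MeOH conditions should convert the aldehyde into the terminal alkyne (C7≡C6) without epimerising the α-stereocentre.

Step 5
Reactants: 7 (4S)-2-bromo-4-methylhex-1-en-5-yne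
Product: 9 (4S)-2-bromo-4-methylhept-1-en-5-yne, via lithium acetylide 8 (not isolated)
Conditions: LiN(SiMe3)2, THF, −78 °C; then MeI, −78 °C to rt
Reagents that add atoms: iodomethane, CI
Why: Deprotonation of the terminal alkyne by a lithium amide that does not exchange the alkenyl bromide, followed by SN2 methylation, should give the methyl alkyne needed for the ring closure.

Step 6
Reactants: 10 propanal; 11 ethyl prop-2-ynoate
Product: 14 ethyl (2Z)-2-[(1S)-1-hydroxypropyl]-3-iodoprop-2-enoate, via iodoallenyl silyl ketene acetal 12 (not isolated), via trimethylsilyl ether 13 (not isolated)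
Conditions: Me3SiI, 20 mol% of the triflimide salt formed from 3,3-diphenyl-1-(2-methylphenyl)tetrahydro-1H,3H-pyrrolo[1,2-c][1,3,2]oxazaborole (the enantiomer that delivers the (S)-carbinol) and HNTf2, EtCN, −78 °C; then 1 M HCl
Reagents that add atoms: iodotrimethylsilane, C[Si](C)(C)I
Why: Catalytic enantioselective β-iodo Morita–Baylis–Hillman-type three-component coupling, in which iodide adds to the propiolate to give iodoallenolate 12, whose Mukaiyama-type aldol with the catalyst-bound aldehyde sets C13 under catalyst control and gives the (Z)-iodoacrylate that later fixes the C11=C12 geometry.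

Step 7
Reactants: 9 (4S)-2-bromo-4-methylhept-1-en-5-yne; 14 ethyl (2Z)-2-[(1S)-1-hydroxypropyl]-3-iodoprop-2-enoate
Product: 17 ethyl (2Z,6S)-2-[(1S)-1-hydroxypropyl]-6-methyl-4-methylidenenon-2-en-7-ynoate, via alkenyllithium 15 (not isolated), via alkenylzinc chloride 16 (not isolated)
Conditions: t-BuLi (2 equiv), Et2O, −78 °C; ZnCl2, THF, −78 to 0 °C; then 14, Pd(OAc)2 (2 mol%), SPhos (4 mol%), THF, rt
Reagents that add atoms: none
Why: Lithium–bromine exchange, transmetalation to zinc and Negishi coupling with the (Z)-iodoacrylate should form the C10–C11 bond with retention of alkene geometry, the alkenylzinc halide (used in slight excess) tolerating the free hydroxyl under Pd(OAc)2/SPhos catalysis.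

Step 8
Reactants: 17 ethyl (2Z,6S)-2-[(1S)-1-hydroxypropyl]-6-methyl-4-methylidenenon-2-en-7-ynoate
Product: 18 (2E,6S)-2-[(1S)-1-hydroxypropyl]-6-methyl-4-methylidenenon-2-en-7-yn-1-ol
Conditions: i-Bu2AlH (3.5 equiv), CH2Cl2, −78 to 0 °C; Rochelle salt
Reagents that add atoms: none
Why: i-Bu2AlH should reduce the conjugated ester in a 1,2-manner to the primary allylic alcohol with the alkene geometry, the alkyne and the diene untouched.

Step 9
Reactants: 18 (2E,6S)-2-[(1S)-1-hydroxypropyl]-6-methyl-4-methylidenenon-2-en-7-yn-1-ol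
Product: 19 (3S,4E,8S)-4-{[tert-butyl(diphenyl)silyl]oxymethyl}-8-methyl-6-methylideneundec-4-en-9-yn-3-ol
Conditions: t-BuPh2SiCl, imidazole, CH2Cl2, 0 °C
Reagents that add atoms: tert-butyl(chloro)diphenylsilane, CC(C)(C)[Si](Cl)(c1ccccc1)c1ccccc1
Why: The bulky silyl chloride should silylate the primary allylic hydroxyl much faster than the hindered secondary one, which leaves C13–OH free for the esterification.

Step 10
Reactants: 20 2-methylidenepropane-1,3-diol
Product: 21 2-{[tert-butyl(diphenyl)silyl]oxymethyl}prop-2-en-1-ol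
Conditions: t-BuPh2SiCl (1 equiv), imidazole, 20 (3 equiv), THF, 0 °C
Reagents that add atoms: tert-butyl(chloro)diphenylsilane, CC(C)(C)[Si](Cl)(c1ccccc1)c1ccccc1
Why: Statistical monosilylation of the symmetrical diol, used in excess, should give the monoether.

Step 11
Reactants: 21 2-{[tert-butyl(diphenyl)silyl]oxymethyl}prop-2-en-1-ol
Product: 22 2-{[tert-butyl(diphenyl)silyl]oxymethyl}prop-2-enal
Conditions: MnO2, CH2Cl2, rt
Reagents that add atoms: none
Why: Manganese dioxide oxidises the allylic alcohol to the 2-substituted acrolein without over-oxidation.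

Step 12
Reactants: 1 (4R)-4-benzyl-3-propanoyl-1,3-oxazolidin-2-one; 22 2-{[tert-butyl(diphenyl)silyl]oxymethyl}prop-2-enal
Product: 25 (4R)-4-benzyl-3-[(2R,3R)-4-{[tert-butyl(diphenyl)silyl]oxymethyl}-3-hydroxy-2-methylpent-4-enoyl]-1,3-oxazolidin-2-one, via dibutylboron enolate 23 (not isolated), via boron aldolate 24 (not isolated)
Conditions: Bu2BOTf, i-Pr2NEt, CH2Cl2, −78 to 0 °C; then 22, −78 to 0 °C; then pH 7 buffer, MeOH, 30% H2O2, 0 °C
Reagents that add atoms: none
Why: Evans syn-aldol, in which the (Z)-boron enolate reacts through a Zimmerman–Traxler chair on the enolate face opposite the benzyl group, setting C2 (R) and the temporary C3 carbinol (R) that later directs the epoxidation.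

Step 13
Reactants: 25 (4R)-4-benzyl-3-[(2R,3R)-4-{[tert-butyl(diphenyl)silyl]oxymethyl}-3-hydroxy-2-methylpent-4-enoyl]-1,3-oxazolidin-2-one
Product: 26 (4R)-4-benzyl-3-[(2R,3R)-4-{[tert-butyl(diphenyl)silyl]oxymethyl}-2-methyl-3-(triethylsilyloxy)pent-4-enoyl]-1,3-oxazolidin-2-one
Conditions: Et3SiOTf, 2,6-lutidine, CH2Cl2, −78 °C
Reagents that add atoms: triethylsilyl trifluoromethanesulfonate, CC[Si](CC)(CC)OS(=O)(=O)C(F)(F)F
Why: Silylation of the hindered secondary alcohol with the silyl triflate at low temperature avoids retro-aldol and masks the hydroxyl for the carboxyl activation to come.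

Step 14
Reactants: 26 (4R)-4-benzyl-3-[(2R,3R)-4-{[tert-butyl(diphenyl)silyl]oxymethyl}-2-methyl-3-(triethylsilyloxy)pent-4-enoyl]-1,3-oxazolidin-2-one
Product: 28 (2R,3R)-4-{[tert-butyl(diphenyl)silyl]oxymethyl}-2-methyl-3-(triethylsilyloxy)pent-4-enoic acid, via peroxy acid 27 (not isolated)
Conditions: LiOH, 30% H2O2, THF/H2O, 0 °C; then Na2SO3; then 1 M HCl to pH 3
Reagents that add atoms: hydrogen peroxide, OO
Why: Lithium hydroperoxide attacks the exocyclic imide carbonyl selectively without epimerising C2, sulfite reduces the peracid, and the auxiliary is recovered.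

Step 15
Reactants: 28 (2R,3R)-4-{[tert-butyl(diphenyl)silyl]oxymethyl}-2-methyl-3-(triethylsilyloxy)pent-4-enoic acid; 19 (3S,4E,8S)-4-{[tert-butyl(diphenyl)silyl]oxymethyl}-8-methyl-6-methylideneundec-4-en-9-yn-3-ol
Product: 30 (3S,4E,8S)-4-{[tert-butyl(diphenyl)silyl]oxymethyl}-8-methyl-6-methylideneundec-4-en-9-yn-3-yl (2R,3R)-4-{[tert-butyl(diphenyl)silyl]oxymethyl}-2-methyl-3-(triethylsilyloxy)pent-4-enoate, via mixed anhydride 29 (not isolated)
Conditions: 2,4,6-trichlorobenzoyl chloride, Et3N, toluene, rt; then 19, DMAP, toluene, rt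
Reagents that add atoms: none
Why: Yamaguchi esterification through the mixed anhydride and DMAP should acylate the hindered secondary allylic alcohol with retention at C13, the β-silyloxy group blocking self-acylation.

Step 16
Reactants: 30 the seco ester with the C3 triethylsilyl ether
Product: 31 (3S,4E,8S)-4-{[tert-butyl(diphenyl)silyl]oxymethyl}-8-methyl-6-methylideneundec-4-en-9-yn-3-yl (2R,3R)-4-{[tert-butyl(diphenyl)silyl]oxymethyl}-3-hydroxy-2-methylpent-4-enoate
Conditions: PPTS, MeOH/CH2Cl2, 0 °C to rt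
Reagents that add atoms: none
Why: Mild acid methanolysis should remove the secondary triethylsilyl ether while the two tert-butyldiphenylsilyl ethers, far more stable to acid, remain.

Step 17
Reactants: 31 the C3-hydroxy seco ester
Product: 32 (3S,4E,8S)-4-{[tert-butyl(diphenyl)silyl]oxymethyl}-8-methyl-6-methylideneundec-4-en-9-yn-3-yl (2R,3R)-3-[(2R)-2-{[tert-butyl(diphenyl)silyl]oxymethyl}oxiran-2-yl]-3-hydroxy-2-methylpropanoate
Conditions: VO(acac)2 (5 mol%), t-BuOOH, CH2Cl2, 0 °C to rt
Reagents that add atoms: tert-butyl hydroperoxide, CC(C)(C)OO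
Why: Hydroxyl-directed vanadium-catalysed epoxidation, in which the C3 alkoxide delivers oxygen to the C4=C5 face that keeps C2 away from the geminal CH2OSi group (A(1,2) strain), should give the erythro (3,4-anti) epoxy alcohol and thus the (4R) centre, while π-bonds without a free allylic hydroxyl are not oxidised.

Step 18
Reactants: 32 the epoxy alcohol seco ester
Product: 34 (3R,4R,5R,7E,9S,12E,14S)-5,13-bis{[tert-butyl(diphenyl)silyl]oxymethyl}-14-ethyl-4,5-dihydroxy-3,7,9-trimethyl-11-methylidene-1-oxacyclotetradeca-7,12-dien-2-one, via diethylborinate 33 (not isolated)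
Conditions: Ni(cod)2 (20 mol%; cod = 1,5-cyclooctadiene), PBu3 (40 mol%), Et3B (4 equiv), toluene, 60 °C, slow addition of 32 (0.002 M); then aq. NH4Cl
Reagents that add atoms: none
Why: Proposed new method: a nickel-catalysed reductive alkyne–epoxide coupling used as a 14-membered macrocyclisation on a 2,2-disubstituted epoxide and an unactivated methyl alkyne, the closest known reaction type being the Ni(cod)2/PBu3/Et3B reductive coupling of aryl alkynes or 1,3-enynes with terminal monosubstituted epoxides, known intermolecularly and for five- and six-membered ring closure. Mechanistically, zerovalent nickel should open the epoxide by SN2-type oxidative addition at the unhindered C5 methylene (the C4–O bond is untouched, so the C4 configuration from step 17 is retained), the alkyne should insert syn into the Ni–C5 bond with C5 going to the methyl-bearing C6, Et3B should transmetalate the nickel alkoxide and supply an ethyl group that β-eliminates to a nickel hydride, and C–H reductive elimination should place H on C7 cis to C5, which is the (6E) geometry. The ring closes in the endo mode at both partners (C4 and C5 of the epoxide and C6 and C7 of the alkyne all end up in the 14-membered ring), the alternative being a 13-membered ring with an exocyclic ethylidene. No new stereocentre is formed, and the alkene geometry is controlled by the syn addition. Regioselectivity at the alkyne relies on the size difference between methyl and the branched C8 substituent (possibly helped by transient coordination of the C10 methylidene), regioselectivity at the epoxide on the quaternary nature of C4, and chemoselectivity requires that epoxide activation outpaces ionisation of the dienylic C13 ester, which the fully substituted C12 should disfavour; the free C3 hydroxyl should be tolerated because the coupling itself produces an alkoxide, and high dilution suppresses oligomers.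

Step 19
Reactants: 34 the macrocyclic 3,4-diol
Product: 35 (3R,5R,7E,9S,12E,14S)-5,13-bis{[tert-butyl(diphenyl)silyl]oxymethyl}-14-ethyl-5-hydroxy-3,7,9-trimethyl-11-methylidene-1-oxacyclotetradeca-7,12-diene-2,4-dione
Conditions: Dess–Martin periodinane, pyridine, CH2Cl2, 0 °C
Reagents that add atoms: none
Why: Dess–Martin oxidation should convert the secondary C3 carbinol into the ketone without touching the tertiary C4 hydroxyl, the buffered non-basic medium leaving the now acidic C2 stereocentre untouched.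

Step 20
Reactants: 35 the bis-silylated keto lactone
Product: 36 (3R,5R,7E,9S,12E,14S)-14-ethyl-5-hydroxy-5,13-bis(hydroxymethyl)-3,7,9-trimethyl-11-methylidene-1-oxacyclotetradeca-7,12-diene-2,4-dione
Conditions: HF·pyridine, pyridine, THF, 0 °C to rt
Reagents that add atoms: none
Why: Fluoride cleavage of the two primary silyl ethers under weakly acidic, buffered conditions should avoid base-induced retro-Claisen opening or translactonisation of the β-keto lactone.

**Compound list**

1 | (4R)-4-benzyl-3-propanoyl-1,3-oxazolidin-2-one | CCC(=O)N1[C@H](Cc2ccccc2)COC1=O | starting material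
2 | 2,3-dibromoprop-1-ene | C=C(Br)CBr | starting material
3 | sodium (Z)-enolate of 1 (formed in the flask) | C/C=C(\[O-])N1[C@H](Cc2ccccc2)COC1=O.[Na+] | intermediate
4 | (4R)-4-benzyl-3-[(2S)-4-bromo-2-methylpent-4-enoyl]-1,3-oxazolidin-2-one | O=C([C@@H](C)CC(Br)=C)N1[C@H](Cc2ccccc2)COC1=O | intermediate
5 | (2S)-4-bromo-2-methylpent-4-en-1-ol | OC[C@@H](C)CC(Br)=C | intermediate
6 | (2S)-4-bromo-2-methylpent-4-enal | O=C[C@@H](C)CC(Br)=C | intermediate
7 | (4S)-2-bromo-4-methylhex-1-en-5-yne | C#C[C@@H](C)CC(Br)=C | intermediate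
8 | lithium acetylide of 7 (formed in the flask) | [Li]C#C[C@@H](C)CC(Br)=C | intermediate
9 | (4S)-2-bromo-4-methylhept-1-en-5-yne | CC#C[C@@H](C)CC(Br)=C | intermediate
10 | propanal | CCC=O | starting material
11 | ethyl prop-2-ynoate | C#CC(=O)OCC | starting material
12 | 1-ethoxy-3-iodo-1-(trimethylsilyloxy)propa-1,2-diene (formed in the flask) | CCOC(O[Si](C)(C)C)=C=CI | intermediate
13 | trimethylsilyl ether of 14 (formed in the flask) | I/C=C(\C(=O)OCC)[C@H](CC)O[Si](C)(C)C | intermediate
14 | ethyl (2Z)-2-[(1S)-1-hydroxypropyl]-3-iodoprop-2-enoate | I/C=C(\C(=O)OCC)[C@H](CC)O | intermediate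
15 | [(4S)-4-methylhept-1-en-5-yn-2-yl]lithium (formed in the flask) | CC#C[C@@H](C)CC(=C)[Li] | intermediate
16 | [(4S)-4-methylhept-1-en-5-yn-2-yl]zinc chloride (formed in the flask) | CC#C[C@@H](C)CC(=C)[Zn]Cl | intermediate
17 | ethyl (2Z,6S)-2-[(1S)-1-hydroxypropyl]-6-methyl-4-methylidenenon-2-en-7-ynoate | CC#C[C@@H](C)CC(=C)/C=C(\C(=O)OCC)[C@H](CC)O | intermediate
18 | (2E,6S)-2-[(1S)-1-hydroxypropyl]-6-methyl-4-methylidenenon-2-en-7-yn-1-ol | CC#C[C@@H](C)CC(=C)/C=C(\CO)[C@H](CC)O | intermediate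
19 | (3S,4E,8S)-4-{[tert-butyl(diphenyl)silyl]oxymethyl}-8-methyl-6-methylideneundec-4-en-9-yn-3-ol | CC#C[C@@H](C)CC(=C)/C=C(\CO[Si](c1ccccc1)(c1ccccc1)C(C)(C)C)[C@H](CC)O | intermediate
20 | 2-methylidenepropane-1,3-diol | C=C(CO)CO | starting material
21 | 2-{[tert-butyl(diphenyl)silyl]oxymethyl}prop-2-en-1-ol | C=C(CO)CO[Si](c1ccccc1)(c1ccccc1)C(C)(C)C | intermediate
22 | 2-{[tert-butyl(diphenyl)silyl]oxymethyl}prop-2-enal | C=C(C=O)CO[Si](c1ccccc1)(c1ccccc1)C(C)(C)C | intermediate
23 | dibutylboron (Z)-enolate of 1 (formed in the flask) | C/C=C(\OB(CCCC)CCCC)N1[C@H](Cc2ccccc2)COC1=O | intermediate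
24 | O-dibutylboryl aldolate of 25 (formed in the flask) | O=C([C@H](C)[C@@H](OB(CCCC)CCCC)C(=C)CO[Si](c1ccccc1)(c1ccccc1)C(C)(C)C)N1[C@H](Cc2ccccc2)COC1=O | intermediate
25 | (4R)-4-benzyl-3-[(2R,3R)-4-{[tert-butyl(diphenyl)silyl]oxymethyl}-3-hydroxy-2-methylpent-4-enoyl]-1,3-oxazolidin-2-one | O=C([C@H](C)[C@@H](O)C(=C)CO[Si](c1ccccc1)(c1ccccc1)C(C)(C)C)N1[C@H](Cc2ccccc2)COC1=O | intermediate
26 | (4R)-4-benzyl-3-[(2R,3R)-4-{[tert-butyl(diphenyl)silyl]oxymethyl}-2-methyl-3-(triethylsilyloxy)pent-4-enoyl]-1,3-oxazolidin-2-one | O=C([C@H](C)[C@@H](O[Si](CC)(CC)CC)C(=C)CO[Si](c1ccccc1)(c1ccccc1)C(C)(C)C)N1[C@H](Cc2ccccc2)COC1=O | intermediate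
27 | peroxy acid corresponding to 28 (formed in the flask) | O=C(OO)[C@H](C)[C@@H](O[Si](CC)(CC)CC)C(=C)CO[Si](c1ccccc1)(c1ccccc1)C(C)(C)C | intermediate
28 | (2R,3R)-4-{[tert-butyl(diphenyl)silyl]oxymethyl}-2-methyl-3-(triethylsilyloxy)pent-4-enoic acid | O=C(O)[C@H](C)[C@@H](O[Si](CC)(CC)CC)C(=C)CO[Si](c1ccccc1)(c1ccccc1)C(C)(C)C | intermediate
29 | mixed anhydride of 28 and 2,4,6-trichlorobenzoic acid (formed in the flask) | O=C(OC(=O)c1c(Cl)cc(Cl)cc1Cl)[C@H](C)[C@@H](O[Si](CC)(CC)CC)C(=C)CO[Si](c1ccccc1)(c1ccccc1)C(C)(C)C | intermediate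
30 | (3S,4E,8S)-4-{[tert-butyl(diphenyl)silyl]oxymethyl}-8-methyl-6-methylideneundec-4-en-9-yn-3-yl (2R,3R)-4-{[tert-butyl(diphenyl)silyl]oxymethyl}-2-methyl-3-(triethylsilyloxy)pent-4-enoate | CC#C[C@@H](C)CC(=C)/C=C(\CO[Si](c1ccccc1)(c1ccccc1)C(C)(C)C)[C@H](CC)OC(=O)[C@H](C)[C@@H](O[Si](CC)(CC)CC)C(=C)CO[Si](c1ccccc1)(c1ccccc1)C(C)(C)C | intermediate
31 | (3S,4E,8S)-4-{[tert-butyl(diphenyl)silyl]oxymethyl}-8-methyl-6-methylideneundec-4-en-9-yn-3-yl (2R,3R)-4-{[tert-butyl(diphenyl)silyl]oxymethyl}-3-hydroxy-2-methylpent-4-enoate | CC#C[C@@H](C)CC(=C)/C=C(\CO[Si](c1ccccc1)(c1ccccc1)C(C)(C)C)[C@H](CC)OC(=O)[C@H](C)[C@@H](O)C(=C)CO[Si](c1ccccc1)(c1ccccc1)C(C)(C)C | intermediate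
32 | (3S,4E,8S)-4-{[tert-butyl(diphenyl)silyl]oxymethyl}-8-methyl-6-methylideneundec-4-en-9-yn-3-yl (2R,3R)-3-[(2R)-2-{[tert-butyl(diphenyl)silyl]oxymethyl}oxiran-2-yl]-3-hydroxy-2-methylpropanoate | CC#C[C@@H](C)CC(=C)/C=C(\CO[Si](c1ccccc1)(c1ccccc1)C(C)(C)C)[C@H](CC)OC(=O)[C@H](C)[C@@H](O)[C@]1(CO[Si](c2ccccc2)(c2ccccc2)C(C)(C)C)CO1 | intermediate
33 | O-diethylboryl ether of 34 at the C4 (ring C5) oxygen (formed in the flask) | C=C1/C=C(\CO[Si](c2ccccc2)(c2ccccc2)C(C)(C)C)[C@H](CC)OC(=O)[C@H](C)[C@@H](O)[C@](OB(CC)CC)(CO[Si](c2ccccc2)(c2ccccc2)C(C)(C)C)C/C(C)=C/[C@@H](C)C1 | intermediate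
34 | (3R,4R,5R,7E,9S,12E,14S)-5,13-bis{[tert-butyl(diphenyl)silyl]oxymethyl}-14-ethyl-4,5-dihydroxy-3,7,9-trimethyl-11-methylidene-1-oxacyclotetradeca-7,12-dien-2-one | C=C1/C=C(\CO[Si](c2ccccc2)(c2ccccc2)C(C)(C)C)[C@H](CC)OC(=O)[C@H](C)[C@@H](O)[C@](O)(CO[Si](c2ccccc2)(c2ccccc2)C(C)(C)C)C/C(C)=C/[C@@H](C)C1 | intermediate
35 | (3R,5R,7E,9S,12E,14S)-5,13-bis{[tert-butyl(diphenyl)silyl]oxymethyl}-14-ethyl-5-hydroxy-3,7,9-trimethyl-11-methylidene-1-oxacyclotetradeca-7,12-diene-2,4-dione | C=C1/C=C(\CO[Si](c2ccccc2)(c2ccccc2)C(C)(C)C)[C@H](CC)OC(=O)[C@H](C)C(=O)[C@](O)(CO[Si](c2ccccc2)(c2ccccc2)C(C)(C)C)C/C(C)=C/[C@@H](C)C1 | intermediate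
36 | (3R,5R,7E,9S,12E,14S)-14-ethyl-5-hydroxy-5,13-bis(hydroxymethyl)-3,7,9-trimethyl-11-methylidene-1-oxacyclotetradeca-7,12-diene-2,4-dione | C=C1/C=C(\CO)[C@H](CC)OC(=O)[C@H](C)C(=O)[C@](O)(CO)C/C(C)=C/[C@@H](C)C1 | target

**Totals**

Total step count: 20.
Longest linear sequence: 14 steps (steps 1–5, 7–9 and 15–20).

**Steps most likely to fail**

1. Step 18 (Proposed new method). The unactivated dialkyl alkyne may insert too slowly into the nickel–carbon bond, so that epoxide isomerisation, oligomerisation, ionisation of the dienylic C13 ester by zerovalent nickel, or translactonisation of the new tertiary alkoxide onto C1 takes over; leakage to the 13-membered ring is a further possibility. The fallback uses known chemistry, sets out from 19 and comes back at 34, and separates hydrometalation from C–C bond formation. Hydrozirconation of 19 with Cp2Zr(H)Cl (excess, THF, 40 °C, zirconium equilibrating to the methyl-bearing carbon) and iodinolysis with I2 should give (3S,4E,8S,9E)-4-{[tert-butyl(diphenyl)silyl]oxymethyl}-10-iodo-8-methyl-6-methylideneundeca-4,9-dien-3-ol F1. Yamaguchi esterification with 28 should give the silyl-protected iodo ester F2, PPTS/MeOH the hydroxy ester F3, and VO(acac)2/t-BuOOH the iodo epoxy alcohol F4, under the conditions of steps 15 to 17. The ring is then closed by a nickel-catalysed reductive cross-electrophile coupling of the alkenyl iodide with the epoxide through the iodohydrin formed in situ (NiCl2(dme), 2,2'-bipyridine, NaI, Et3N·HCl, Zn, DMPU, high dilution). This is a known coupling of sp2 halides with terminal epoxides at the less hindered carbon, and it should give 34.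

2. Step 6. Enantioselectivity may be low with a small unbranched aldehyde, or the (Z)-geometry may erode. The fallback sets out from 10 and 11 and comes back at 14; it replaces asymmetric catalysis by resolution. MgI2-promoted three-component coupling (CH2Cl2, 0 °C) should give racemic ethyl (2Z)-2-(1-hydroxypropyl)-3-iodoprop-2-enoate F5. Lipase-catalysed acylation (Pseudomonas cepacia lipase, vinyl acetate, hexane) should then convert the (R)-enantiomer into ethyl (2Z)-2-[(1R)-1-acetoxypropyl]-3-iodoprop-2-enoate F6 and leave the (S)-alcohol 14, at the cost of at most half the material.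

3. Step 17. Facial selectivity may be poor, or the reaction sluggish, on the flexible late-stage seco ester. The fallback sets out from 25 and comes back at 32; it moves the stereo-determining epoxidation to the small, rigid, crystalline imide, where diastereomers can be separated. VO(acac)2/t-BuOOH on 25 should give the epoxy aldol (4R)-4-benzyl-3-[(2R,3R)-3-[(2R)-2-{[tert-butyl(diphenyl)silyl]oxymethyl}oxiran-2-yl]-3-hydroxy-2-methylpropanoyl]-1,3-oxazolidin-2-one F7, and Et3SiOTf/2,6-lutidine its triethylsilyl ether F8. LiOH/H2O2 should give (2R,3R)-3-[(2R)-2-{[tert-butyl(diphenyl)silyl]oxymethyl}oxiran-2-yl]-2-methyl-3-(triethylsilyloxy)propanoic acid F9, kept as its salt and used at once because γ,δ-epoxy acids lactonise. Yamaguchi esterification with 19 should give the silyl-protected epoxy seco ester F10, and PPTS/MeOH returns to 32.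

**Further compounds**

F1 | step 18 | (3S,4E,8S,9E)-4-{[tert-butyl(diphenyl)silyl]oxymethyl}-10-iodo-8-methyl-6-methylideneundeca-4,9-dien-3-ol | I/C(C)=C/[C@@H](C)CC(=C)/C=C(\CO[Si](c1ccccc1)(c1ccccc1)C(C)(C)C)[C@H](CC)O
F2 | step 18 | ester of F1 with 28 (C3 triethylsilyl ether) | I/C(C)=C/[C@@H](C)CC(=C)/C=C(\CO[Si](c1ccccc1)(c1ccccc1)C(C)(C)C)[C@H](CC)OC(=O)[C@H](C)[C@@H](O[Si](CC)(CC)CC)C(=C)CO[Si](c1ccccc1)(c1ccccc1)C(C)(C)C
F3 | step 18 | C3-hydroxy iodo seco ester | I/C(C)=C/[C@@H](C)CC(=C)/C=C(\CO[Si](c1ccccc1)(c1ccccc1)C(C)(C)C)[C@H](CC)OC(=O)[C@H](C)[C@@H](O)C(=C)CO[Si](c1ccccc1)(c1ccccc1)C(C)(C)C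
F4 | step 18 | iodo epoxy alcohol seco ester | I/C(C)=C/[C@@H](C)CC(=C)/C=C(\CO[Si](c1ccccc1)(c1ccccc1)C(C)(C)C)[C@H](CC)OC(=O)[C@H](C)[C@@H](O)[C@]1(CO[Si](c2ccccc2)(c2ccccc2)C(C)(C)C)CO1
F5 | step 6 | ethyl (2Z)-2-(1-hydroxypropyl)-3-iodoprop-2-enoate (racemic) | I/C=C(\C(=O)OCC)C(CC)O
F6 | step 6 | ethyl (2Z)-2-[(1R)-1-acetoxypropyl]-3-iodoprop-2-enoate | I/C=C(\C(=O)OCC)[C@@H](CC)OC(C)=O
F7 | step 17 | (4R)-4-benzyl-3-[(2R,3R)-3-[(2R)-2-{[tert-butyl(diphenyl)silyl]oxymethyl}oxiran-2-yl]-3-hydroxy-2-methylpropanoyl]-1,3-oxazolidin-2-one | O=C([C@H](C)[C@@H](O)[C@]1(CO[Si](c3ccccc3)(c3ccccc3)C(C)(C)C)CO1)N1[C@H](Cc2ccccc2)COC1=O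
F8 | step 17 | triethylsilyl ether of F7 | O=C([C@H](C)[C@@H](O[Si](CC)(CC)CC)[C@]1(CO[Si](c3ccccc3)(c3ccccc3)C(C)(C)C)CO1)N1[C@H](Cc2ccccc2)COC1=O
F9 | step 17 | (2R,3R)-3-[(2R)-2-{[tert-butyl(diphenyl)silyl]oxymethyl}oxiran-2-yl]-2-methyl-3-(triethylsilyloxy)propanoic acid | O=C(O)[C@H](C)[C@@H](O[Si](CC)(CC)CC)[C@]1(CO[Si](c2ccccc2)(c2ccccc2)C(C)(C)C)CO1
F10 | step 17 | ester of F9 with 19 (C3 triethylsilyl ether of 32) | CC#C[C@@H](C)CC(=C)/C=C(\CO[Si](c1ccccc1)(c1ccccc1)C(C)(C)C)[C@H](CC)OC(=O)[C@H](C)[C@@H](O[Si](CC)(CC)CC)[C@]1(CO[Si](c2ccccc2)(c2ccccc2)C(C)(C)C)CO1
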